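**Plan**
- Retrosynthetic cuts: the two aryl O–MOM bonds; C4a–C5 of ring A, with C5 as a ketene released from a dioxinone; O1–C8a (cyclodehydration) and C4–C4a (dianion Claisen); C8–C8a and C8–prenyl on the dioxinone; the aryl–CMe2 bond and the C2–C3 unit of the B-ring piece.
- Forward order: the B ring is reverse-prenylated, homologated to a β-keto ester and reduced to an (S)-β-silyloxy Weinreb amide; a γ-prenylated keto-dioxinone is joined to it through its dianion; ring C (the pyranone) closes first, ring A second, and the MOM groups come off last.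
- Enabling feature: ring A (C4a, C5, C6, C7, C8, C8a) carries oxygen on C5, C7 and C8a. Once O1 is locked in ring C, C4a is the α-carbon of the vinylogous ester C4(=O)–C4a=C8a–O1 and the only carbon that can reach an acyl C5 in a six-membered closure, so the C8 prenyl group and the O1/O5/O7 roles are fixed in the chain instead of being chosen on an arene.
- Stereochemistry: C2 comes from Ru/(S,S)-TsDPEN transfer hydrogenation of the aryl β-keto ester; no later step breaks a bond at that carbon, and no later step exposes the pyranone or the flavanone to base.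
- A methyl ketone, not an aldehyde, carries the B ring through the allylboronate coupling, because an aldehyde would be allylborated by the prenylboronate.

Key step: step 11

Remark: Ar = 2,4-bis(methoxymethoxy)-5-(2-methylbut-3-en-2-yl)phenyl; the carbon that becomes C8 is configurationally labile, so every intermediate containing it is carried as an epimer and keto–enol mixture, and lithium enolates made and consumed in situ are not counted as separate compounds.

**Step 1**
Reactants: 1 1-(5-bromo-2,4-dihydroxyphenyl)ethan-1-one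
Product: 2 1-[5-bromo-2,4-bis(methoxymethoxy)phenyl]ethan-1-one
Conditions: NaH (2.4 equiv), MOMCl (2.6 equiv), DMF, 0 °C → rt
Reagents that add atoms: chloromethyl methyl ether, COCCl
Why: Williamson-type O-alkylation of both sodium phenoxides (the chelated 2-OH needs the free phenoxide in DMF) should give acetal ethers that withstand all the basic and organometallic steps that follow.

**Step 2**
Reactants: 2 1-[5-bromo-2,4-bis(methoxymethoxy)phenyl]ethan-1-one; 3 prenylboronic acid pinacol ester
Product: 4 1-[2,4-bis(methoxymethoxy)-5-(2-methylbut-3-en-2-yl)phenyl]ethan-1-one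
Conditions: Pd(OAc)2 (5 mol %), D-t-BPF (6 mol %), K3PO4 (3 equiv), THF/H2O (10:1), 60 °C
Reagents that add atoms: none
Why: γ-selective Suzuki–Miyaura allylation, in which SE2′ transmetalation puts palladium on the tertiary carbon and the bulky chelating bisphosphine enforces reductive elimination before σ–π–σ isomerisation, should give the 1,1-dimethylallyl arene, the ketone being inert to the allylboronate.

**Step 3**
Reactants: 4 1-[2,4-bis(methoxymethoxy)-5-(2-methylbut-3-en-2-yl)phenyl]ethan-1-one
Product: 5 methyl 3-Ar-3-oxopropanoate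
Conditions: NaH (3 equiv), (MeO)2CO (5 equiv), THF, reflux; AcOH quench
Reagents that add atoms: dimethyl carbonate, COC(=O)OC
Why: crossed Claisen condensation of the acetophenone sodium enolate with dimethyl carbonate is driven to completion by deprotonation of the β-keto ester formed.

**Step 4**
Reactants: 5 methyl 3-Ar-3-oxopropanoate
Product: 6 methyl (3S)-3-Ar-3-hydroxypropanoate
Conditions: RuCl[(S,S)-TsDPEN](p-cymene) (1 mol %), HCO2H/Et3N (5:2), DMF, 30 °C
Reagents that add atoms: none
Why: Noyori asymmetric transfer hydrogenation of an aryl β-keto ester should deliver hydride to the Re face of the ketone (aryl CH/π contact with the η6-arene of the (S,S)-catalyst) and so set the (S)-carbinol, while isolated alkenes and MOM ethers are untouched.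

**Step 5**
Reactants: 6 methyl (3S)-3-Ar-3-hydroxypropanoate
Product: 7 methyl (3S)-3-Ar-3-(triethylsilyloxy)propanoate
Conditions: TESCl (1.3 equiv), imidazole (2.5 equiv), DMF, 0 °C → rt
Reagents that add atoms: chlorotriethylsilane, CC[Si](Cl)(CC)CC
Why: imidazole-promoted silylation of the secondary benzylic alcohol gives an ether that survives amide formation and dianion chemistry yet leaves under weak acid, silyl triflates being avoided because they attack MOM ethers.

**Step 6**
Reactants: 7 methyl (3S)-3-Ar-3-(triethylsilyloxy)propanoate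
Product: 8 (3S)-3-Ar-N-methoxy-N-methyl-3-(triethylsilyloxy)propanamide
Conditions: MeNHOMe·HCl (2 equiv), i-PrMgCl (4 equiv), THF, −20 → 0 °C
Reagents that add atoms: N,O-dimethylhydroxylamine hydrochloride, CNOC.Cl
Why: ester-to-Weinreb-amide exchange with the chloromagnesium amide of N,O-dimethylhydroxylamine runs at low temperature, too mild for β-elimination of the silyloxy group.

**Step 7**
Reactants: 9 2,2,6-trimethyl-4H-1,3-dioxin-4-one; 10 prenyl bromide
Product: 11 2,2-dimethyl-6-(4-methylpent-3-en-1-yl)-4H-1,3-dioxin-4-one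
Conditions: LDA (1.05 equiv), THF, −78 °C; DMPU, then 10, −78 → −30 °C
Reagents that add atoms: none
Why: γ-alkylation of the lithium dienolate of the dioxinone (a vinylogous acetoacetate) with an allylic bromide in the presence of DMPU installs the future C8 prenyl group.

**Step 8**
Reactants: 11 2,2-dimethyl-6-(4-methylpent-3-en-1-yl)-4H-1,3-dioxin-4-one
Product: 12 2,2-dimethyl-6-(6-methyl-2-oxohept-5-en-3-yl)-4H-1,3-dioxin-4-one (racemic)
Conditions: 11 (2 equiv), LiHMDS (2 equiv), THF, −78 °C; AcCl (1 equiv), −78 → −20 °C; aq NH4Cl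
Reagents that add atoms: acetyl chloride, CC(=O)Cl
Why: γ-C-acylation (vinylogous Claisen) of the dioxinone dienolate with an acid chloride, half of the dienolate acting as base for the more acidic product, should give the keto-dioxinone and forms the C8–C8a bond, the excess of 11 being recovered.

**Step 9**
Reactants: 12 2,2-dimethyl-6-(6-methyl-2-oxohept-5-en-3-yl)-4H-1,3-dioxin-4-one; 8 (3S)-3-Ar-N-methoxy-N-methyl-3-(triethylsilyloxy)propanamide
Product: 13 6-[(10S)-10-Ar-2-methyl-6,8-dioxo-10-(triethylsilyloxy)dec-2-en-5-yl]-2,2-dimethyl-4H-1,3-dioxin-4-one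
Conditions: 12 (2.2 equiv), LDA (4.4 equiv), THF, −78 → −40 °C; 8 (1 equiv), −78 → −30 °C; AcOH/THF quench at −78 °C
Reagents that add atoms: none
Why: Claisen-type acylation of the 1,3-dianion of a keto-dioxinone at its terminal methyl carbon by a Weinreb amide (the chelated tetrahedral adduct prevents over-addition) forms the C4–C4a bond without touching the carbinol centre, and the cold acidic quench avoids base-induced aldol aromatisation of the diketo-dioxinone.

**Step 10**
Reactants: 13 6-[(10S)-10-Ar-2-methyl-6,8-dioxo-10-(triethylsilyloxy)dec-2-en-5-yl]-2,2-dimethyl-4H-1,3-dioxin-4-one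
Product: 15 6-{1-[(2S)-2-Ar-4-oxo-3,4-dihydro-2H-pyran-6-yl]-4-methylpent-3-en-1-yl}-2,2-dimethyl-4H-1,3-dioxin-4-one, via δ-hydroxy-β-diketone 14 (not isolated)
Conditions: PPTS (0.2 equiv), MeOH/CH2Cl2 (1:1), 0 °C → rt; concentrate; PPTS (0.1 equiv), 4 Å MS, PhMe, 40 °C
Reagents that add atoms: none
Why: weak-acid methanolysis of the TES ether frees the δ-hydroxyl, which adds to the C8a carbonyl (six-membered hemiketal) and dehydrates to the vinylogous ester (cyclodehydration to a 2,3-dihydro-4H-pyran-4-one) without breaking any bond at C2, so the configuration is retained, and PPTS is too weak to cleave aryl MOM ethers or the dioxinone.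

**Step 11**
Reactants: 15 6-{1-[(2S)-2-Ar-4-oxo-3,4-dihydro-2H-pyran-6-yl]-4-methylpent-3-en-1-yl}-2,2-dimethyl-4H-1,3-dioxin-4-one
Product: 17 (2S)-2-Ar-5,7-dihydroxy-8-(3-methylbut-2-en-1-yl)-2,3-dihydro-4H-chromen-4-one, via acylketene 16 (not isolated)
Conditions: PhMe (ca. 2 mM), 110 °C, syringe-pump addition of 15, N2 sweep to remove acetone
Reagents that add atoms: none
Why: Proposed new method: heating expels acetone from the dioxinone by retro-[4+2] to give acylketene 16, whose C7 ketone enolises toward the doubly activated C8–H to a dienylketene (C5=C6–C7(OH)=C8–C8a=C4a) that bonds C4a to the ketene carbon C5, and two tautomerisations then aromatise the ring; the polar description is attack of the vinylogous-ester α-carbon C4a on the ketene. The closest known reactions are the thermal conversion of 6-(2-oxoalkyl)dioxinones into 4-hydroxy-2-pyranones (same acylketene, enol oxygen as nucleophile), the 6π-electrocyclisation of dienylketenes to phenols, and the base-mediated Claisen/Dieckmann cyclisation of polyketo esters to phloroglucinols. Ring A (C4a, C5, C6, C7, C8, C8a) closes as a six-membered carbocycle, a disrotatory 6π-electrocyclisation or, in polar terms, a 6-exo-dig C-acylation. No stereocentre is formed, the labile side-chain centre becomes the sp2 carbon C8 and C2 is a spectator. The step needs carbon rather than oxygen acylation and ring closure rather than intermolecular capture: O1 is already an ether inside ring C, so oxygen attack (pyranone formation) is impossible and an aldol closure from C6 onto C4 would give a meta-bridged ring that cannot aromatise, which leaves C4a as the only nucleophile that can reach C5 in a six-membered closure, and high dilution with slow addition keeps ketene dimerisation and acylation of product phenols down. Since no base is present, E1cB opening of the dihydropyranone or of the flavanone at O1–C2 should not occur and the C2 configuration should be carried through intact.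

**Step 12**
Reactants: 17 (2S)-2-Ar-5,7-dihydroxy-8-(3-methylbut-2-en-1-yl)-2,3-dihydro-4H-chromen-4-one
Product: 18 (2S)-2-[2,4-dihydroxy-5-(2-methylbut-3-en-2-yl)phenyl]-5,7-dihydroxy-8-(3-methylbut-2-en-1-yl)-2,3-dihydro-4H-chromen-4-one (AChE-IN-17)
Conditions: HCl (1.25 M in MeOH), THF, 0 °C → rt
Reagents that add atoms: none
Why: acid-catalysed acetal exchange with methanol removes both aryl MOM ethers under conditions in common use for prenylated flavanones, and short exposure at or below room temperature should avoid prenyl–phenol cyclisation to chromans and acid-induced opening at C2.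

**Compound list** (Ar = 2,4-bis(methoxymethoxy)-5-(2-methylbut-3-en-2-yl)phenyl)

1 | 1-(5-bromo-2,4-dihydroxyphenyl)ethan-1-one | CC(=O)c1cc(Br)c(O)cc1O | starting material
2 | 1-[5-bromo-2,4-bis(methoxymethoxy)phenyl]ethan-1-one | CC(=O)c1cc(Br)c(OCOC)cc1OCOC | intermediate
3 | prenylboronic acid pinacol ester | CC(C)=CCB1OC(C)(C)C(C)(C)O1 | starting material
4 | 1-[2,4-bis(methoxymethoxy)-5-(2-methylbut-3-en-2-yl)phenyl]ethan-1-one | C=CC(C)(C)c1cc(C(C)=O)c(OCOC)cc1OCOC | intermediate
5 | methyl 3-Ar-3-oxopropanoate | C=CC(C)(C)c1cc(C(=O)CC(=O)OC)c(OCOC)cc1OCOC | intermediate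
6 | methyl (3S)-3-Ar-3-hydroxypropanoate | C=CC(C)(C)c1cc([C@@H](O)CC(=O)OC)c(OCOC)cc1OCOC | intermediate
7 | methyl (3S)-3-Ar-3-(triethylsilyloxy)propanoate | C=CC(C)(C)c1cc([C@@H](O[Si](CC)(CC)CC)CC(=O)OC)c(OCOC)cc1OCOC | intermediate
8 | (3S)-3-Ar-N-methoxy-N-methyl-3-(triethylsilyloxy)propanamide | C=CC(C)(C)c1cc([C@@H](O[Si](CC)(CC)CC)CC(=O)N(C)OC)c(OCOC)cc1OCOC | intermediate
9 | 2,2,6-trimethyl-4H-1,3-dioxin-4-one | CC1=CC(=O)OC(C)(C)O1 | starting material
10 | prenyl bromide (1-bromo-3-methylbut-2-ene) | CC(C)=CCBr | starting material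
11 | 2,2-dimethyl-6-(4-methylpent-3-en-1-yl)-4H-1,3-dioxin-4-one | CC(C)=CCCC1=CC(=O)OC(C)(C)O1 | intermediate
12 | 2,2-dimethyl-6-(6-methyl-2-oxohept-5-en-3-yl)-4H-1,3-dioxin-4-one (racemic) | CC(=O)C(CC=C(C)C)C1=CC(=O)OC(C)(C)O1 | intermediate
13 | 6-[(10S)-10-Ar-2-methyl-6,8-dioxo-10-(triethylsilyloxy)dec-2-en-5-yl]-2,2-dimethyl-4H-1,3-dioxin-4-one (C5 epimers) | C=CC(C)(C)c1cc([C@@H](O[Si](CC)(CC)CC)CC(=O)CC(=O)C(CC=C(C)C)C2=CC(=O)OC(C)(C)O2)c(OCOC)cc1OCOC | intermediate
14 | 6-[(10S)-10-Ar-10-hydroxy-2-methyl-6,8-dioxodec-2-en-5-yl]-2,2-dimethyl-4H-1,3-dioxin-4-one (C5 epimers; not isolated) | C=CC(C)(C)c1cc([C@@H](O)CC(=O)CC(=O)C(CC=C(C)C)C2=CC(=O)OC(C)(C)O2)c(OCOC)cc1OCOC | intermediate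
15 | 6-{1-[(2S)-2-Ar-4-oxo-3,4-dihydro-2H-pyran-6-yl]-4-methylpent-3-en-1-yl}-2,2-dimethyl-4H-1,3-dioxin-4-one (side-chain epimers) | C=CC(C)(C)c1cc([C@@H]2CC(=O)C=C(O2)C(CC=C(C)C)C3=CC(=O)OC(C)(C)O3)c(OCOC)cc1OCOC | intermediate
16 | 4-[(2S)-2-Ar-4-oxo-3,4-dihydro-2H-pyran-6-yl]-7-methyl-3-oxoocta-1,6-dien-1-one (acylketene; not isolated) | C=CC(C)(C)c1cc([C@@H]2CC(=O)C=C(O2)C(CC=C(C)C)C(=O)C=C=O)c(OCOC)cc1OCOC | intermediate
17 | (2S)-2-Ar-5,7-dihydroxy-8-(3-methylbut-2-en-1-yl)-2,3-dihydro-4H-chromen-4-one | C=CC(C)(C)c1cc([C@@H]2CC(=O)c3c(O)cc(O)c(CC=C(C)C)c3O2)c(OCOC)cc1OCOC | intermediate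
18 | (2S)-2-[2,4-dihydroxy-5-(2-methylbut-3-en-2-yl)phenyl]-5,7-dihydroxy-8-(3-methylbut-2-en-1-yl)-2,3-dihydro-4H-chromen-4-one | C=CC(C)(C)c1cc([C@@H]2CC(=O)c3c(O)cc(O)c(CC=C(C)C)c3O2)c(O)cc1O | target

**Step count**
Total: 12 steps. Longest linear sequence: 10 steps (1–6, then 9–12); steps 7 and 8 form the second branch.

**Steps most likely to fail**

Step 11. The acylketene may be consumed between molecules (acylation of the phenolic product, dimerisation) faster than C4a reaches C5, or enolisation toward C8 may be too slow at 110 °C. The fallback uses known chemistry and sets out from 15. Heating 15 in toluene with methanol traps the ketene as methyl 4-[(2S)-2-Ar-4-oxo-3,4-dihydro-2H-pyran-6-yl]-7-methyl-3-oxooct-6-enoate F1 (dioxinone alcoholysis). F1 is then treated with magnesium methoxide in methanol at or below room temperature, a Claisen/Dieckmann closure of a polyketo ester in which the dienolate formed at C8 attacks the ester through C4a and methoxide is lost. The route is rejoined at 17; the reaction time is kept short to limit retro-oxa-Michael opening at C2.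

Step 9. Addition of the α-branched dianion to the amide may be slow, so that proton transfer to the amide α-CH2 and loss of silyloxide compete, and the diketo-dioxinone may undergo aldol aromatisation to a resorcylate during work-up. The fallback replaces the Claisen acylation by aldol addition and oxidation and sets out from 8. DIBAL-H reduction at −78 °C should give (3S)-3-Ar-3-(triethylsilyloxy)propanal F2. Aldol addition of the dianion of 12 to this more electrophilic partner should give 6-[(10S)-10-Ar-8-hydroxy-2-methyl-6-oxo-10-(triethylsilyloxy)dec-2-en-5-yl]-2,2-dimethyl-4H-1,3-dioxin-4-one F3. Dess–Martin oxidation buffered with NaHCO3 then rejoins the route at 13.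

Step 2. σ–π–σ isomerisation of the allylpalladium intermediate may lead to the linear prenyl isomer, or the hindered, electron-rich bromide may stall while the allylboronate is protodeboronated. The fallback is an aromatic Claisen route that sets out from 10 together with commercial 2,4-dihydroxyacetophenone. O-alkylation of the non-chelated 4-OH (K2CO3, acetone) should give 1-{2-hydroxy-4-[(3-methylbut-2-en-1-yl)oxy]phenyl}ethan-1-one F4. MOM protection of the 2-OH gives 1-{2-(methoxymethoxy)-4-[(3-methylbut-2-en-1-yl)oxy]phenyl}ethan-1-one F5. Heating in N,N-diethylaniline (ca. 190 °C) should bring about the [3,3] shift, which delivers the inverted allyl group to the less hindered ortho carbon C5 and gives 1-[4-hydroxy-2-(methoxymethoxy)-5-(2-methylbut-3-en-2-yl)phenyl]ethan-1-one F6. MOM protection of the freed 4-OH rejoins the route at 4.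

**Further compounds**
F1 | step 11 | methyl 4-[(2S)-2-Ar-4-oxo-3,4-dihydro-2H-pyran-6-yl]-7-methyl-3-oxooct-6-enoate | C=CC(C)(C)c1cc([C@@H]2CC(=O)C=C(O2)C(CC=C(C)C)C(=O)CC(=O)OC)c(OCOC)cc1OCOC
F2 | step 9 | (3S)-3-Ar-3-(triethylsilyloxy)propanal | C=CC(C)(C)c1cc([C@@H](O[Si](CC)(CC)CC)CC=O)c(OCOC)cc1OCOC
F3 | step 9 | 6-[(10S)-10-Ar-8-hydroxy-2-methyl-6-oxo-10-(triethylsilyloxy)dec-2-en-5-yl]-2,2-dimethyl-4H-1,3-dioxin-4-one | C=CC(C)(C)c1cc([C@@H](O[Si](CC)(CC)CC)CC(O)CC(=O)C(CC=C(C)C)C2=CC(=O)OC(C)(C)O2)c(OCOC)cc1OCOC
F4 | step 2 | 1-{2-hydroxy-4-[(3-methylbut-2-en-1-yl)oxy]phenyl}ethan-1-one | CC(=O)c1ccc(OCC=C(C)C)cc1O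
F5 | step 2 | 1-{2-(methoxymethoxy)-4-[(3-methylbut-2-en-1-yl)oxy]phenyl}ethan-1-one | CC(=O)c1ccc(OCC=C(C)C)cc1OCOC
F6 | step 2 | 1-[4-hydroxy-2-(methoxymethoxy)-5-(2-methylbut-3-en-2-yl)phenyl]ethan-1-one | C=CC(C)(C)c1cc(C(C)=O)c(OCOC)cc1O
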